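**Plan** (cembrane numbering: C1 carries the isopropyl group, C4 the CO2Me group (C18), C7 the acetate, C8 the methyl group (C19) and the lactone oxygen, C12 the lactone carbonyl carbon C20)

1. Retrosynthesis cuts C1–C14 first (fourteen-membered carbocycle), then C11=C12 together with C13=C14 (ring-closing enyne metathesis, seven-membered lactone), then the C20–O ester bond, C3=C4 (Horner–Wadsworth–Emmons) and C4–C5 (phosphonate alkylation).
2. Forward: the chain C1–C11 is joined from hex-1-en-5-yne (carboalumination/oxirane), a phosphonoacetate and a (Z)-β-iodoenal; C7/C8 are oxidised; the C8 propiolate closes the lactone by enyne metathesis, which also creates the C12 vinyl group (C13=C14); the last step closes the carbocycle.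
3. Stereochemistry: C7 and C8 come from Shi epoxidation of the (E)-C7=C8 alkene (reagent control, R,R) followed by acid hydrolysis with inversion at C8. The C1=C2 geometry comes from trans-hydroalumination/iodination, and C3=C4 from the olefination; both are kept in the ring closure. C11=C12 is cis by ring constraint.
4. Enabling feature: the seven-membered lactone (O, C20, C12, C11, C10, C9, C8) with its cis C11=C12 bond holds the C12 arm (C13, C14) and the C8 side chain (C7 to C1) on the same side. C13=C14 is the only monosubstituted alkene and C1–I the only C(sp2)–I bond of the precursor.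

Key step: step 13

Assumption: the D-fructose-derived Shi ketone is taken to give the (2R,3R)-oxirane from the (E)-trialkyl alkene of 13, as it does with other trans-trisubstituted alkenes.

**Step 1**
Reactants: 1 3-methylbut-1-yne
Product: 2 4-methylpent-2-yn-1-ol
Conditions: n-BuLi, THF, −78 °C; (CH2O)n, −78 → 23 °C; aq. NH4Cl
Reagents that add atoms: paraformaldehyde (formaldehyde unit), C=O
Why: Addition of the lithium acetylide to formaldehyde (acetylide hydroxymethylation) is a standard one-carbon extension and creates no stereocentre.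

**Step 2**
Reactants: 2 4-methylpent-2-yn-1-ol
Product: 4 (2Z)-3-iodo-4-methylpent-2-en-1-ol, via cyclic alkenylaluminate 3 (not isolated)
Conditions: NaAlH2(OCH2CH2OMe)2 (Red-Al), Et2O, 0 → 23 °C; EtOAc; then I2, THF, −78 → 0 °C
Reagents that add atoms: iodine, II; NaAlH2(OCH2CH2OMe)2, [Na+].[AlH2-](OCCOC)OCCOC (its aluminium and alkoxy groups stay in 3 only)
Why: Hydroxyl-directed trans-hydroalumination of the propargylic alcohol places aluminium on C3 in a five-membered alkoxyaluminate and iodinolysis with retention gives the (Z)-iodoalkene (hydroalumination–iodination), so the geometry follows from the anti addition of H and Al.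

**Step 3**
Reactants: 4 (2Z)-3-iodo-4-methylpent-2-en-1-ol
Product: 5 (2Z)-3-iodo-4-methylpent-2-enal
Conditions: MnO2, CH2Cl2, 23 °C, dark
Reagents that add atoms: none
Why: Activated MnO2 oxidises allylic alcohols to enals under neutral conditions (allylic alcohol oxidation), which should leave the (Z)-β-iodoenal geometry unchanged.

**Step 4**
Reactants: 6 hex-1-en-5-yne
Product: 9 (3E)-4-methylocta-3,7-dien-1-ol, via alkenyldimethylalane 7 (not isolated), via lithium alanate 8 (not isolated)
Conditions: Me3Al, Cp2ZrCl2 (25 mol%), CH2Cl2, 0 → 23 °C; volatiles removed; n-BuLi, hexane/THF, −30 °C; oxirane, −30 → 0 °C; aq. HCl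
Reagents that add atoms: trimethylaluminium, C[Al](C)C; n-butyllithium, [Li]CCCC (stays in 8 only); oxirane, C1CO1
Why: Zirconium-catalysed syn-carboalumination of the terminal alkyne (Negishi carboalumination, the unactivated terminal alkene being far slower) fixes the (E)-trisubstituted alkene, and the alanate formed with n-BuLi opens oxirane with retention of alkene geometry to give the homoallylic alcohol.

**Step 5**
Reactants: 9 (3E)-4-methylocta-3,7-dien-1-ol
Product: 10 (5E)-8-iodo-5-methylocta-1,5-diene
Conditions: PPh3, I2, imidazole, CH2Cl2, 0 → 23 °C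
Reagents that add atoms: iodine, II
Why: Appel-type iodination of the primary alcohol through its alkoxyphosphonium iodide (SN2) touches neither alkene and creates no stereocentre.

**Step 6**
Reactants: 10 (5E)-8-iodo-5-methylocta-1,5-diene; 11 methyl 2-(diethoxyphosphoryl)acetate
Product: 12 methyl (5E)-2-(diethoxyphosphoryl)-6-methyldeca-5,9-dienoate
Conditions: NaH, 11 (2 equiv), DMSO, 23 → 50 °C
Reagents that add atoms: none
Why: SN2 C-alkylation of the sodium phosphonoacetate by the primary iodide (alkylation of a stabilised carbanion, excess 11 against dialkylation) gives the α-alkyl phosphonate, whose new stereocentre is racemic and is destroyed in step 7.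

**Step 7**
Reactants: 12 methyl (5E)-2-(diethoxyphosphoryl)-6-methyldeca-5,9-dienoate; 5 (2Z)-3-iodo-4-methylpent-2-enal
Product: 13 methyl (2E,4Z)-5-iodo-6-methyl-2-[(3E)-4-methylocta-3,7-dien-1-yl]hepta-2,4-dienoate
Conditions: NaH, THF, 0 °C; then 5, 0 → 23 °C
Reagents that add atoms: none
Why: Horner–Wadsworth–Emmons olefination of the α-alkyl phosphonoacetate with the unhindered conjugated aldehyde should favour the (2E)-enoate (ester trans to the dienyl chain) through reversible, thermodynamically controlled addition, while the (Z)-iodoalkene is carried through unchanged.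

**Step 8**
Reactants: 13 methyl (2E,4Z)-5-iodo-6-methyl-2-[(3E)-4-methylocta-3,7-dien-1-yl]hepta-2,4-dienoate
Product: 14 methyl (2E,4Z)-2-{2-[(2R,3R)-3-(but-3-en-1-yl)-3-methyloxiran-2-yl]ethyl}-5-iodo-6-methylhepta-2,4-dienoate
Conditions: D-fructose-derived Shi ketone (30 mol%), KHSO5 (as Oxone, 2KHSO5·KHSO4·K2SO4), K2CO3, Bu4NHSO4, MeCN/CH2(OMe)2/aq. Na2B4O7 buffer, 0 °C
Reagents that add atoms: potassium peroxymonosulfate (KHSO5), [K+].[O-]S(=O)(=O)OO
Why: In the Shi asymmetric epoxidation the chiral dioxirane transfers oxygen through a spiro transition state to one face of the isolated, electron-rich (E)-trisubstituted alkene and sets C7 and C8 as (R,R) by reagent control, the terminal alkene and the electron-poor iododienoate being much slower.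

**Step 9**
Reactants: 14 (the (2R,3R)-epoxide)
Product: 15 methyl (2E,4Z)-2-[(3R,4S)-3,4-dihydroxy-4-methyloct-7-en-1-yl]-5-iodo-6-methylhepta-2,4-dienoate
Conditions: HClO4 (cat.), THF/H2O (3:1), 0 → 23 °C
Reagents that add atoms: water, O
Why: In this acid-catalysed epoxide hydrolysis water opens the protonated epoxide at the tertiary carbon C8 with inversion while C7 keeps its C–O bond, so the (7R,8R)-epoxide gives the anti (7R,8S)-diol.

**Step 10**
Reactants: 15 (the (3R,4S)-diol)
Product: 16 methyl (2E,4Z)-2-[(3R,4S)-3-acetoxy-4-hydroxy-4-methyloct-7-en-1-yl]-5-iodo-6-methylhepta-2,4-dienoate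
Conditions: Ac2O, pyridine, DMAP (cat.), CH2Cl2, 0 °C
Reagents that add atoms: acetic anhydride, CC(=O)OC(C)=O
Why: DMAP-catalysed acetylation takes the secondary C7 hydroxyl and leaves the hindered tertiary C8 hydroxyl free (selective acylation), with no change at either stereocentre.

**Step 11**
Reactants: 16 (the C7 acetate, C8 alcohol); 17 prop-2-ynoic acid
Product: 18 methyl (2E,4Z)-2-[(3R,4S)-3-acetoxy-4-methyl-4-(prop-2-ynoyloxy)oct-7-en-1-yl]-5-iodo-6-methylhepta-2,4-dienoate
Conditions: DCC, DMAP (10 mol%), CH2Cl2, −20 → 0 °C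
Reagents that add atoms: none
Why: Steglich esterification is the carbodiimide method that acylates tertiary alcohols, and the low temperature and catalytic DMAP limit addition of the base to the ynoate; the C8–O bond is not broken, so its configuration is kept.

**Step 12**
Reactants: 18 (the C8 propiolate)
Product: 19 methyl (2E,4Z)-2-{(3R)-3-acetoxy-3-[(2S)-6-ethenyl-2-methyl-7-oxo-2,3,4,7-tetrahydrooxepin-2-yl]propyl}-5-iodo-6-methylhepta-2,4-dienoate
Conditions: second-generation Grubbs catalyst RuCl2(=CHPh)(H2IMes)(PCy3) (10 mol%), toluene (5 mM), 80 °C, argon; product used at once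
Reagents that add atoms: none
Why: In this ring-closing enyne metathesis the ruthenium alkylidene formed at the terminal alkene (C11) adds to the ynoate in the exo mode to make C11=C12, and the resulting C13 vinylcarbene takes a CH2 group from the alkene of the next substrate molecule, so the seven-membered (necessarily cis) enoate lactone and the C13=C14 vinyl group arise together while the trisubstituted alkenes stay inert.

**Step 13**
Reactants: 19 (the 6-ethenyl lactone with the (Z)-alkenyl iodide)
Product: 21 Sarcrassin D, via B-alkyl-9-BBN borane 20 (not isolated)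
Conditions: 9-BBN (1.5 equiv), THF, 0 → 23 °C; then slow addition (syringe pump) to Pd(dppf)Cl2 (20 mol%), AsPh3 (40 mol%), Cs2CO3 (3 equiv), DMF/THF/H2O, 45 °C, final concentration 1 mM
Reagents that add atoms: 9-borabicyclo[3.3.1]nonane (9-BBN), B1C2CCCC1CCC2 (boron and ring stay in 20 only; 21 keeps one hydrogen)
Why: 9-BBN adds anti-Markovnikov to C13=C14, the only monosubstituted alkene of 19, and puts boron on C14 (borane 20); zerovalent palladium then inserts into the C1–I bond, the base-activated borane transfers its primary alkyl group to palladium, and reductive elimination forms the C1–C14 bond. The closest known reaction type is the one-pot hydroboration/intramolecular B-alkyl Suzuki–Miyaura coupling used to close macrocyclic carbocycles at an alkenyl–alkyl bond. The fourteen-membered carbocycle closes end to end (C14 of the C12 arm onto C1 of the C8 side chain, both on palladium, under slow-addition high dilution), and the seven-membered lactone already present becomes the fused second ring. No stereocentre is formed: the C1=C2 geometry is carried over with retention from the (Z)-iodide, so that C14 ends cis to C3, and C7, C8, C3=C4 and C11=C12 are not touched. The step needs chemoselective hydroboration, which is secured because the dienoate and enoate alkenes are trisubstituted and electron-poor and the esters do not react with 9-BBN at room temperature. It also needs ring closure in preference to oligomerisation, which is secured by dilution and by the cis C11=C12 bond of the lactone, which turns the C12 arm and the C8 side chain to the same side.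

**Compound list**

1 | 3-methylbut-1-yne | CC(C)C#C | starting material
2 | 4-methylpent-2-yn-1-ol | CC(C)C#CCO | intermediate
3 | sodium 2,2-bis(2-methoxyethoxy)-3-(propan-2-yl)-2,5-dihydro-1,2-oxaluminol-2-uide (cyclic (Z)-alkenylaluminate) | [Na+].CC(C)C1=CCO[Al-]1(OCCOC)OCCOC | intermediate
4 | (2Z)-3-iodo-4-methylpent-2-en-1-ol | OC/C=C(/C(C)C)I | intermediate
5 | (2Z)-3-iodo-4-methylpent-2-enal | O=C/C=C(/C(C)C)I | intermediate
6 | hex-1-en-5-yne | C=CCCC#C | starting material
7 | dimethyl[(1E)-2-methylhexa-1,5-dien-1-yl]alumane | C=CCC/C(C)=C/[Al](C)C | intermediate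
8 | lithium butyl(dimethyl)[(1E)-2-methylhexa-1,5-dien-1-yl]aluminate | [Li+].C=CCC/C(C)=C/[Al-](C)(C)CCCC | intermediate
9 | (3E)-4-methylocta-3,7-dien-1-ol | OCC/C=C(\C)CCC=C | intermediate
10 | (5E)-8-iodo-5-methylocta-1,5-diene | ICC/C=C(\C)CCC=C | intermediate
11 | methyl 2-(diethoxyphosphoryl)acetate | CCOP(=O)(CC(=O)OC)OCC | starting material
12 | methyl (5E)-2-(diethoxyphosphoryl)-6-methyldeca-5,9-dienoate (racemic at C2) | COC(=O)C(CC/C=C(\C)CCC=C)P(=O)(OCC)OCC | intermediate
13 | methyl (2E,4Z)-5-iodo-6-methyl-2-[(3E)-4-methylocta-3,7-dien-1-yl]hepta-2,4-dienoate | COC(=O)/C(=C/C=C(/C(C)C)I)CC/C=C(\C)CCC=C | intermediate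
14 | methyl (2E,4Z)-2-{2-[(2R,3R)-3-(but-3-en-1-yl)-3-methyloxiran-2-yl]ethyl}-5-iodo-6-methylhepta-2,4-dienoate | COC(=O)/C(=C/C=C(/C(C)C)I)CC[C@H]1O[C@]1(C)CCC=C | intermediate
15 | methyl (2E,4Z)-2-[(3R,4S)-3,4-dihydroxy-4-methyloct-7-en-1-yl]-5-iodo-6-methylhepta-2,4-dienoate | COC(=O)/C(=C/C=C(/C(C)C)I)CC[C@@H](O)[C@@](C)(O)CCC=C | intermediate
16 | methyl (2E,4Z)-2-[(3R,4S)-3-acetoxy-4-hydroxy-4-methyloct-7-en-1-yl]-5-iodo-6-methylhepta-2,4-dienoate | COC(=O)/C(=C/C=C(/C(C)C)I)CC[C@@H](OC(C)=O)[C@@](C)(O)CCC=C | intermediate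
17 | prop-2-ynoic acid (propiolic acid) | OC(=O)C#C | starting material
18 | methyl (2E,4Z)-2-[(3R,4S)-3-acetoxy-4-methyl-4-(prop-2-ynoyloxy)oct-7-en-1-yl]-5-iodo-6-methylhepta-2,4-dienoate | COC(=O)/C(=C/C=C(/C(C)C)I)CC[C@@H](OC(C)=O)[C@@](C)(OC(=O)C#C)CCC=C | intermediate
19 | methyl (2E,4Z)-2-{(3R)-3-acetoxy-3-[(2S)-6-ethenyl-2-methyl-7-oxo-2,3,4,7-tetrahydrooxepin-2-yl]propyl}-5-iodo-6-methylhepta-2,4-dienoate | COC(=O)/C(=C/C=C(/C(C)C)I)CC[C@@H](OC(C)=O)[C@]1(C)CCC=C(C=C)C(=O)O1 | intermediate
20 | methyl (2E,4Z)-2-{(3R)-3-acetoxy-3-[(2S)-6-[2-(9-borabicyclo[3.3.1]nonan-9-yl)ethyl]-2-methyl-7-oxo-2,3,4,7-tetrahydrooxepin-2-yl]propyl}-5-iodo-6-methylhepta-2,4-dienoate | COC(=O)/C(=C/C=C(/C(C)C)I)CC[C@@H](OC(C)=O)[C@]1(C)CCC=C(CCB2C3CCCC2CCC3)C(=O)O1 | intermediate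
21 | Sarcrassin D (7R,8S in cembrane numbering) | COC(=O)/C1=C/C=C(/C(C)C)CCC2=CCC[C@](C)(OC2=O)[C@H](OC(C)=O)CC1 | target

**Step count and risks**

Total step count: 13. Longest linear sequence: 10 steps (steps 4 to 13, from 6 to 21).

Steps most likely to fail, most risky first:

Step 13. What may go wrong: the ring closure may lose to intermolecular coupling (oligomerisation) or to protodeboronation, and the aqueous base may hydrolyse the acetate or the lactone during the long addition. The fallback sets out from 19 and comes back at 21, and it replaces the aqueous boron coupling by an anhydrous, base-free zinc coupling of an isolated halide. Hydroboration of 19 with 9-BBN (through 20) and oxidation with NaBO3·4H2O would give primary alcohol F1, kept away from acid and base because its hydroxyl could attack the lactone carbonyl. I2, PPh3 and imidazole would convert it into primary iodide F2. Zinc insertion (Zn dust, LiCl, THF, 25 °C), which is much faster into the alkyl than into the alkenyl C–I bond, would give alkylzinc iodide F3. Slow addition of F3 to Pd(dppf)Cl2 in THF/NMP would close C1–C14 by an intramolecular Negishi coupling to 21.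

Step 12. What may go wrong: the electron-poor alkyne may turn over slowly (the C13 vinylcarbene can be held by the ester carbonyl), and the 2-acyl-1,3-diene product may dimerise by cycloaddition before it is used. The fallback sets out from 16 and comes back at 21, and it avoids both the ynoate and the diene. α-Methylene-γ-butyrolactone would be saponified (NaOH, H2O) to sodium 4-hydroxy-2-methylidenebutanoate F4, silylated (TBSCl, imidazole, DMF) to bis-silyl compound F5, and the silyl ester cleaved (K2CO3, MeOH/H2O) to 4-silyloxy acid F6. Steglich esterification of 16 with F6 would give acrylate ester F7. Ordinary diene ring-closing metathesis (second-generation Grubbs catalyst RuCl2(=CHPh)(H2IMes)(PCy3), toluene, 80 °C) would give lactone silyl ether F8, which carries C13 and C14 as a 2-silyloxyethyl group. Ph3PBr2 in CH2Cl2 would convert the silyl ether directly into primary bromide F9, so that no free C14 alcohol is formed. NaI in acetone would give primary iodide F2, which goes on through alkylzinc iodide F3 to 21 as described for step 13.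

Step 11. What may go wrong: acylation of the hindered tertiary alcohol may be slower than N-acylurea formation and than base-induced oligomerisation of propiolic acid. The fallback sets out from 14 and comes back at 18, and it forms the C8–O bond instead of the acyl–O bond. Propiolic acid (excess, CH2Cl2, 0 °C) would open the protonated epoxide at the tertiary carbon C8 with inversion, the same stereochemical course as step 9, to give hydroxy propiolate F10. Immediate acetylation of the secondary alcohol (Ac2O, pyridine, 0 °C), before the propiolate can migrate, would give 18.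

**Further compounds**

F1 | step 13 | methyl (2E,4Z)-2-{(3R)-3-acetoxy-3-[(2S)-6-(2-hydroxyethyl)-2-methyl-7-oxo-2,3,4,7-tetrahydrooxepin-2-yl]propyl}-5-iodo-6-methylhepta-2,4-dienoate | COC(=O)/C(=C/C=C(/C(C)C)I)CC[C@@H](OC(C)=O)[C@]1(C)CCC=C(CCO)C(=O)O1
F2 | step 13 | methyl (2E,4Z)-2-{(3R)-3-acetoxy-3-[(2S)-6-(2-iodoethyl)-2-methyl-7-oxo-2,3,4,7-tetrahydrooxepin-2-yl]propyl}-5-iodo-6-methylhepta-2,4-dienoate | COC(=O)/C(=C/C=C(/C(C)C)I)CC[C@@H](OC(C)=O)[C@]1(C)CCC=C(CCI)C(=O)O1
F3 | step 13 | iodo{2-[(2S)-2-{(1R)-1-acetoxy-4-(methoxycarbonyl)-7-iodo-8-methylnona-4,6-dien-1-yl}-2-methyl-7-oxo-2,3,4,7-tetrahydrooxepin-6-yl]ethyl}zinc (alkylzinc iodide from F2) | COC(=O)/C(=C/C=C(/C(C)C)I)CC[C@@H](OC(C)=O)[C@]1(C)CCC=C(CC[Zn]I)C(=O)O1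
F4 | step 12 | sodium 4-hydroxy-2-methylidenebutanoate | [Na+].OCCC(=C)C([O-])=O
F5 | step 12 | tert-butyldimethylsilyl 4-[(tert-butyldimethylsilyl)oxy]-2-methylidenebutanoate | C=C(CCO[Si](C)(C)C(C)(C)C)C(=O)O[Si](C)(C)C(C)(C)C
F6 | step 12 | 4-[(tert-butyldimethylsilyl)oxy]-2-methylidenebutanoic acid | C=C(CCO[Si](C)(C)C(C)(C)C)C(O)=O
F7 | step 12 | methyl (2E,4Z)-2-[(3R,4S)-3-acetoxy-4-({4-[(tert-butyldimethylsilyl)oxy]-2-methylidenebutanoyl}oxy)-4-methyloct-7-en-1-yl]-5-iodo-6-methylhepta-2,4-dienoate | COC(=O)/C(=C/C=C(/C(C)C)I)CC[C@@H](OC(C)=O)[C@@](C)(OC(=O)C(=C)CCO[Si](C)(C)C(C)(C)C)CCC=C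
F8 | step 12 | methyl (2E,4Z)-2-{(3R)-3-acetoxy-3-[(2S)-6-{2-[(tert-butyldimethylsilyl)oxy]ethyl}-2-methyl-7-oxo-2,3,4,7-tetrahydrooxepin-2-yl]propyl}-5-iodo-6-methylhepta-2,4-dienoate | COC(=O)/C(=C/C=C(/C(C)C)I)CC[C@@H](OC(C)=O)[C@]1(C)CCC=C(CCO[Si](C)(C)C(C)(C)C)C(=O)O1
F9 | step 12 | methyl (2E,4Z)-2-{(3R)-3-acetoxy-3-[(2S)-6-(2-bromoethyl)-2-methyl-7-oxo-2,3,4,7-tetrahydrooxepin-2-yl]propyl}-5-iodo-6-methylhepta-2,4-dienoate | COC(=O)/C(=C/C=C(/C(C)C)I)CC[C@@H](OC(C)=O)[C@]1(C)CCC=C(CCBr)C(=O)O1
F10 | step 11 | methyl (2E,4Z)-2-[(3R,4S)-3-hydroxy-4-methyl-4-(prop-2-ynoyloxy)oct-7-en-1-yl]-5-iodo-6-methylhepta-2,4-dienoate | COC(=O)/C(=C/C=C(/C(C)C)I)CC[C@@H](O)[C@@](C)(OC(=O)C#C)CCC=C
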